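**Plan**

1. Locants: ring B = C1 (CH–CH3), C2, C3, C4 (CH–side chain); ring A = C4a, C5 (H), C6 (CO2Me), C7 (OMe), C8 (OH), C8a; side chain = C11 (CH–CH3), C12–C14, C15 (CH–CH3), C16 (CH2OH).
2. Retrosynthetic cuts, in order: C6–CO2Me (ortho-lithiation), ring-B bond C1–C2, C8a–vinyl and C2–Br (back to a vinyl group on C4), C4–C11 (allylation of an aldehyde), C13–C14 (alkyl–alkyl coupling).
3. Forward: the C11–C16 chain aldehyde is made first and joined to a ready-made ring A at C4–C11; ring B is closed late by the C1–C2 bond and the ester is added afterwards.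
4. Enabling feature: C1 is a benzylic CH(CH3) on C8a, and C2 is an unbranched CH2 five bonds away (C1–C8a–C4a–C4–C3–C2). A C8a vinyl group plus a C2 bromide is therefore the whole precursor: a chiral copper hydride adds to the vinyl group (making the methyl and a C1–Cu bond) and C1 then displaces bromide at C2.
5. Stereochemistry: C15 from (R)-3-bromo-2-methylpropan-1-ol; C4 and C11 together from an iridium/amine dual-catalysed allylation; C1 from the copper ligand, helped by the trans-1,4 preference of ring B.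

Key step: step 13

Assumption: the antipodes named for the chiral ligand and amine in step 6, for the ligand in step 13 and for the CBS reagent in the step 6 fallback follow the usual facial models. Each controls one centre on its own and would be exchanged for its mirror image if a trial showed the opposite sense.

**Route**

Step 1
Reactants: 1 (R)-3-bromo-2-methylpropan-1-ol
Product: 2 (R)-(3-bromo-2-methylpropoxy)(tert-butyl)dimethylsilane
Conditions: TBSCl, imidazole, DMF, 0 °C to rt
Reagents that add atoms: tert-butyldimethylsilyl chloride, CC(C)(C)[Si](C)(C)Cl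
Why: Imidazole-promoted silylation of the primary alcohol; the stereocentre (future C15) is not touched.

Step 2
Reactants: 2 (R)-(3-bromo-2-methylpropoxy)(tert-butyl)dimethylsilane; 3 5-bromopent-1-ene
Product: 5 (S)-tert-butyldimethyl[(2-methyloct-7-en-1-yl)oxy]silane, via pent-4-en-1-ylmagnesium bromide 4 (not isolated)
Conditions: 3, Mg, THF, rt; then 2, Li2CuCl4 (3 mol%), NMP, THF, 0 °C to rt
Reagents that add atoms: magnesium, [Mg] (metal of 4 only)
Why: Copper-catalysed Grignard–alkyl bromide coupling (Kochi-type) forms the C13–C14 bond at a primary carbon, so the adjacent stereocentre keeps its geometry (the descriptor changes to S by priority only).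

Step 3
Reactants: 5 (S)-tert-butyldimethyl[(2-methyloct-7-en-1-yl)oxy]silane
Product: 7 (S)-7-(tert-butyldimethylsilyloxy)-6-methylheptanal, via 1,2,4-trioxolane 6 (not isolated)
Conditions: O3, CH2Cl2, −78 °C; then PPh3, −78 °C to rt
Reagents that add atoms: ozone, [O-][O+]=O
Why: Ozonolysis with reductive work-up cleaves the terminal alkene to the aldehyde; the silyl ether is inert.

Step 4
Reactants: 8 2-bromo-3-hydroxy-4-methoxybenzaldehyde
Product: 9 2-bromo-4-methoxy-3-(methoxymethoxy)benzaldehyde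
Conditions: MOMCl, iPr2NEt, CH2Cl2, 0 °C to rt
Reagents that add atoms: chloromethyl methyl ether, COCCl
Why: O-alkylation of the phenol gives a MOM acetal that withstands the organometallic, hydride and basic steps ahead and is removed by acid at the end.

Step 5
Reactants: 9 2-bromo-4-methoxy-3-(methoxymethoxy)benzaldehyde
Product: 10 rac-1-[2-bromo-4-methoxy-3-(methoxymethoxy)phenyl]prop-2-en-1-ol
Conditions: CH2=CHMgBr, THF, −78 to 0 °C; aqueous work-up
Reagents that add atoms: vinylmagnesium bromide, C=C[Mg]Br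
Why: Grignard 1,2-addition to the aldehyde gives the racemic branched allylic alcohol (its carbinol carbon is the future C4); the aryl bromide does not exchange with a vinyl Grignard at low temperature.

Step 6
Reactants: 10 rac-1-[2-bromo-4-methoxy-3-(methoxymethoxy)phenyl]prop-2-en-1-ol; 7 (S)-7-(tert-butyldimethylsilyloxy)-6-methylheptanal
Product: 11 (2S,3S)-3-[2-bromo-4-methoxy-3-(methoxymethoxy)phenyl]-2-[(4S)-5-(tert-butyldimethylsilyloxy)-4-methylpentyl]pent-4-enal
Conditions: [Ir(cod)Cl]2 (3 mol%), (R)-BINOL-derived N-(dibenzo[b,f]azepin-5-yl) phosphoramidite–olefin ligand (12 mol%), (R)-2-{bis[3,5-bis(trifluoromethyl)phenyl](trimethylsilyloxy)methyl}pyrrolidine (15 mol%), (MeO)2P(O)OH (promoter), ClCH2CH2Cl, 25 °C; 7 in 1.5-fold excess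
Reagents that add atoms: none
Why: Stereodivergent dual-catalytic α-allylation of a linear aldehyde (iridium-catalysed allylic substitution merged with enamine catalysis): both enantiomers of 10 ionise to one allyl-iridium species whose attacked face (C4) is fixed by the phosphoramidite–olefin ligand, while the enamine of 7 reacts through the face left open by the amine catalyst (C11), which should give the branched anti-(2S,3S) aldehyde.

Step 7
Reactants: 11 (2S,3S)-3-[2-bromo-4-methoxy-3-(methoxymethoxy)phenyl]-2-[(4S)-5-(tert-butyldimethylsilyloxy)-4-methylpentyl]pent-4-enal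
Product: 12 (2S,3S)-3-[2-bromo-4-methoxy-3-(methoxymethoxy)phenyl]-2-[(4S)-5-(tert-butyldimethylsilyloxy)-4-methylpentyl]pent-4-en-1-ol
Conditions: NaBH4, MeOH, 0 °C
Reagents that add atoms: none
Why: Borohydride reduction of the aldehyde, done at once so that the α-centre (C11) cannot epimerise; nothing else is reducible.

Step 8
Reactants: 12 (2S,3S)-3-[2-bromo-4-methoxy-3-(methoxymethoxy)phenyl]-2-[(4S)-5-(tert-butyldimethylsilyloxy)-4-methylpentyl]pent-4-en-1-ol
Product: 13 (2S,3S)-3-[2-bromo-4-methoxy-3-(methoxymethoxy)phenyl]-2-[(4S)-5-(tert-butyldimethylsilyloxy)-4-methylpentyl]pent-4-en-1-yl 4-methylbenzenesulfonate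
Conditions: TsCl, Et3N, DMAP (cat.), CH2Cl2, 0 °C to rt
Reagents that add atoms: 4-toluenesulfonyl chloride, Cc1ccc(cc1)S(Cl)(=O)=O
Why: Sulfonylation of the primary alcohol activates the carbon that is to become the methyl group on C11.

Step 9
Reactants: 13 (2S,3S)-3-[2-bromo-4-methoxy-3-(methoxymethoxy)phenyl]-2-[(4S)-5-(tert-butyldimethylsilyloxy)-4-methylpentyl]pent-4-en-1-yl 4-methylbenzenesulfonate
Product: 14 tert-butyl{[(2S,6S,7S)-7-[2-bromo-4-methoxy-3-(methoxymethoxy)phenyl]-2,6-dimethylnon-8-en-1-yl]oxy}dimethylsilane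
Conditions: LiEt3BH, THF, 0 °C to rt
Reagents that add atoms: none
Why: SN2 hydride displacement of a β-branched primary tosylate by LiEt3BH gives the C11 methyl group; aryl bromide, alkene and both ethers are inert.

Step 10
Reactants: 14 tert-butyl{[(2S,6S,7S)-7-[2-bromo-4-methoxy-3-(methoxymethoxy)phenyl]-2,6-dimethylnon-8-en-1-yl]oxy}dimethylsilane
Product: 16 (3S,4S,8S)-3-[2-bromo-4-methoxy-3-(methoxymethoxy)phenyl]-9-(tert-butyldimethylsilyloxy)-4,8-dimethylnonan-1-ol, via B-alkyl-9-BBN borane 15 (not isolated)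
Conditions: 9-BBN, THF, 0 °C to rt; then NaOH, H2O2, 0 °C to rt
Reagents that add atoms: hydrogen peroxide, OO; 9-borabicyclo[3.3.1]nonane, B1C2CCCC1CCC2 (boron bicycle of 15 only)
Why: Anti-Markovnikov hydroboration–oxidation places oxygen on the terminal carbon C2; the borane is oxidised before any palladium is present, so no boron–aryl coupling can occur.

Step 11
Reactants: 16 (3S,4S,8S)-3-[2-bromo-4-methoxy-3-(methoxymethoxy)phenyl]-9-(tert-butyldimethylsilyloxy)-4,8-dimethylnonan-1-ol
Product: 17 (3S,4S,8S)-9-(tert-butyldimethylsilyloxy)-3-[2-ethenyl-4-methoxy-3-(methoxymethoxy)phenyl]-4,8-dimethylnonan-1-ol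
Conditions: vinylboronic acid pinacol ester, Pd(OAc)2 (5 mol%), SPhos (10 mol%), K3PO4, toluene/H2O, 90 °C
Reagents that add atoms: vinylboronic acid pinacol ester, C=CB1OC(C)(C)C(C)(C)O1
Why: Suzuki–Miyaura coupling with a biarylphosphine suited to a doubly ortho-substituted aryl bromide installs the C8a vinyl group (future C1 and its methyl); the free alcohol is tolerated.

Step 12
Reactants: 17 (3S,4S,8S)-9-(tert-butyldimethylsilyloxy)-3-[2-ethenyl-4-methoxy-3-(methoxymethoxy)phenyl]-4,8-dimethylnonan-1-ol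
Product: 18 {[(2S,6S,7S)-9-bromo-7-[2-ethenyl-4-methoxy-3-(methoxymethoxy)phenyl]-2,6-dimethylnonyl]oxy}(tert-butyl)dimethylsilane
Conditions: CBr4, PPh3, CH2Cl2, 0 °C
Reagents that add atoms: tetrabromomethane, BrC(Br)(Br)Br
Why: Appel reaction converts the primary alcohol into the bromide under near-neutral conditions that spare the MOM acetal, the silyl ether and the styrene.

Step 13
Reactants: 18 {[(2S,6S,7S)-9-bromo-7-[2-ethenyl-4-methoxy-3-(methoxymethoxy)phenyl]-2,6-dimethylnonyl]oxy}(tert-butyl)dimethylsilane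
Product: 19 tert-butyl{[(2S,6S)-6-[(1S,4R)-6-methoxy-5-(methoxymethoxy)-4-methyl-1,2,3,4-tetrahydronaphthalen-1-yl]-2-methylheptyl]oxy}dimethylsilane
Conditions: Cu(OAc)2 (5 mol%), (R)-DTBM-SEGPHOS (5.5 mol%), (MeO)2MeSiH (3 equiv), LiOMe (3 equiv), THF, rt to 40 °C
Reagents that add atoms: none
Why: Copper-hydride-catalysed enantioselective intramolecular hydroalkylation: the ligated copper hydride formed from Cu(OAc)2, the bisphosphine and the silane adds across the C8a vinyl group with Markovnikov regiochemistry, which makes the C1 methyl group and a benzylic C1–Cu bond, and this organocopper then displaces bromide at C2. The closest known reaction type is the copper-hydride-catalysed cyclisation of bromide-tethered styrenes to enantioenriched indanes, cyclopentanes and six-membered heterocycles. Ring B closes in a 6-exo-tet mode, the C–Br bond being exocyclic to the forming ring C1–C2–C3–C4–C4a–C8a. The C1 centre is set in the hydrocupration by the (R)-DTBM-SEGPHOS ligand and carried into the product by C–C bond formation with retention at the copper-bearing carbon, which should give (1R) in the locants of the plan. The step needs benzylic regioselectivity (secured by the aryl group on the alkene), alkylation faster than protonation of the organocopper or reduction of the bromide (secured by the six-membered intramolecular closure, the branch at C4 and LiOMe turnover of the copper bromide), and the 1,4-trans relation, which the substrate supports because only in the trans isomer can the C4 chain and the C1 methyl both sit pseudoaxial, away from C5–H and the C8 oxygen.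

Step 14
Reactants: 19 tert-butyl{[(2S,6S)-6-[(1S,4R)-6-methoxy-5-(methoxymethoxy)-4-methyl-1,2,3,4-tetrahydronaphthalen-1-yl]-2-methylheptyl]oxy}dimethylsilane
Product: 21 methyl (5R,8S)-8-[(2S,6S)-7-(tert-butyldimethylsilyloxy)-6-methylheptan-2-yl]-3-methoxy-4-(methoxymethoxy)-5-methyl-5,6,7,8-tetrahydronaphthalene-2-carboxylate, via C6-aryllithium 20 (not isolated)
Conditions: n-BuLi, TMEDA, THF, −20 to 0 °C; then added to ClCO2Me (3 equiv), THF, −78 °C
Reagents that add atoms: methyl chloroformate, COC(=O)Cl; n-butyllithium, [Li]CCCC (lithium of 20 only)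
Why: Directed ortho-metalation: C6–H is the only ring hydrogen ortho to an oxygen substituent (the C7 methoxy group), and inverse addition of the aryllithium to excess chloroformate gives the methyl ester without ketone formation.

Step 15
Reactants: 21 methyl (5R,8S)-8-[(2S,6S)-7-(tert-butyldimethylsilyloxy)-6-methylheptan-2-yl]-3-methoxy-4-(methoxymethoxy)-5-methyl-5,6,7,8-tetrahydronaphthalene-2-carboxylate
Product: 22 methyl (5R,8S)-4-hydroxy-8-[(2S,6S)-7-hydroxy-6-methylheptan-2-yl]-3-methoxy-5-methyl-5,6,7,8-tetrahydronaphthalene-2-carboxylate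
Conditions: HCl (1.25 M in MeOH), 0 °C to rt
Reagents that add atoms: none
Why: Acid-catalysed methanolysis removes the MOM acetal and the silyl ether in one operation; the methyl ester is unchanged in methanol and no stereocentre is acidic under these conditions.

**Compound list**

1 | (R)-3-bromo-2-methylpropan-1-ol | BrC[C@H](C)CO | starting material
2 | (R)-(3-bromo-2-methylpropoxy)(tert-butyl)dimethylsilane | BrC[C@H](C)CO[Si](C)(C)C(C)(C)C | intermediate
3 | 5-bromopent-1-ene | C=CCCCBr | starting material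
4 | pent-4-en-1-ylmagnesium bromide | C=CCCC[Mg]Br | intermediate
5 | (S)-tert-butyldimethyl[(2-methyloct-7-en-1-yl)oxy]silane | C=CCCCC[C@H](C)CO[Si](C)(C)C(C)(C)C | intermediate
6 | 3-[(5S)-6-(tert-butyldimethylsilyloxy)-5-methylhexyl]-1,2,4-trioxolane (ozonide, both configurations at the ring carbon) | C1(CCCC[C@H](C)CO[Si](C)(C)C(C)(C)C)OCOO1 | intermediate
7 | (S)-7-(tert-butyldimethylsilyloxy)-6-methylheptanal | O=CCCCC[C@H](C)CO[Si](C)(C)C(C)(C)C | intermediate
8 | 2-bromo-3-hydroxy-4-methoxybenzaldehyde | COc1ccc(C=O)c(Br)c1O | starting material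
9 | 2-bromo-4-methoxy-3-(methoxymethoxy)benzaldehyde | COCOc1c(OC)ccc(C=O)c1Br | intermediate
10 | rac-1-[2-bromo-4-methoxy-3-(methoxymethoxy)phenyl]prop-2-en-1-ol | COCOc1c(OC)ccc(C(O)C=C)c1Br | intermediate
11 | (2S,3S)-3-[2-bromo-4-methoxy-3-(methoxymethoxy)phenyl]-2-[(4S)-5-(tert-butyldimethylsilyloxy)-4-methylpentyl]pent-4-enal | COCOc1c(OC)ccc([C@@H](C=C)[C@@H](C=O)CCC[C@H](C)CO[Si](C)(C)C(C)(C)C)c1Br | intermediate
12 | (2S,3S)-3-[2-bromo-4-methoxy-3-(methoxymethoxy)phenyl]-2-[(4S)-5-(tert-butyldimethylsilyloxy)-4-methylpentyl]pent-4-en-1-ol | COCOc1c(OC)ccc([C@@H](C=C)[C@@H](CO)CCC[C@H](C)CO[Si](C)(C)C(C)(C)C)c1Br | intermediate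
13 | (2S,3S)-3-[2-bromo-4-methoxy-3-(methoxymethoxy)phenyl]-2-[(4S)-5-(tert-butyldimethylsilyloxy)-4-methylpentyl]pent-4-en-1-yl 4-methylbenzenesulfonate | COCOc1c(OC)ccc([C@@H](C=C)[C@@H](COS(=O)(=O)c2ccc(C)cc2)CCC[C@H](C)CO[Si](C)(C)C(C)(C)C)c1Br | intermediate
14 | tert-butyl{[(2S,6S,7S)-7-[2-bromo-4-methoxy-3-(methoxymethoxy)phenyl]-2,6-dimethylnon-8-en-1-yl]oxy}dimethylsilane | COCOc1c(OC)ccc([C@@H](C=C)[C@@H](C)CCC[C@H](C)CO[Si](C)(C)C(C)(C)C)c1Br | intermediate
15 | 9-[(3S,4S,8S)-3-[2-bromo-4-methoxy-3-(methoxymethoxy)phenyl]-9-(tert-butyldimethylsilyloxy)-4,8-dimethylnonyl]-9-borabicyclo[3.3.1]nonane | COCOc1c(OC)ccc([C@@H](CCB2C3CCCC2CCC3)[C@@H](C)CCC[C@H](C)CO[Si](C)(C)C(C)(C)C)c1Br | intermediate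
16 | (3S,4S,8S)-3-[2-bromo-4-methoxy-3-(methoxymethoxy)phenyl]-9-(tert-butyldimethylsilyloxy)-4,8-dimethylnonan-1-ol | COCOc1c(OC)ccc([C@@H](CCO)[C@@H](C)CCC[C@H](C)CO[Si](C)(C)C(C)(C)C)c1Br | intermediate
17 | (3S,4S,8S)-9-(tert-butyldimethylsilyloxy)-3-[2-ethenyl-4-methoxy-3-(methoxymethoxy)phenyl]-4,8-dimethylnonan-1-ol | COCOc1c(OC)ccc([C@@H](CCO)[C@@H](C)CCC[C@H](C)CO[Si](C)(C)C(C)(C)C)c1C=C | intermediate
18 | {[(2S,6S,7S)-9-bromo-7-[2-ethenyl-4-methoxy-3-(methoxymethoxy)phenyl]-2,6-dimethylnonyl]oxy}(tert-butyl)dimethylsilane | COCOc1c(OC)ccc([C@@H](CCBr)[C@@H](C)CCC[C@H](C)CO[Si](C)(C)C(C)(C)C)c1C=C | intermediate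
19 | tert-butyl{[(2S,6S)-6-[(1S,4R)-6-methoxy-5-(methoxymethoxy)-4-methyl-1,2,3,4-tetrahydronaphthalen-1-yl]-2-methylheptyl]oxy}dimethylsilane | COc1ccc2c(c1OCOC)[C@H](C)CC[C@H]2[C@@H](C)CCC[C@H](C)CO[Si](C)(C)C(C)(C)C | intermediate
20 | [(5R,8S)-8-[(2S,6S)-7-(tert-butyldimethylsilyloxy)-6-methylheptan-2-yl]-3-methoxy-4-(methoxymethoxy)-5-methyl-5,6,7,8-tetrahydronaphthalen-2-yl]lithium | COc1c([Li])cc2c(c1OCOC)[C@H](C)CC[C@H]2[C@@H](C)CCC[C@H](C)CO[Si](C)(C)C(C)(C)C | intermediate
21 | methyl (5R,8S)-8-[(2S,6S)-7-(tert-butyldimethylsilyloxy)-6-methylheptan-2-yl]-3-methoxy-4-(methoxymethoxy)-5-methyl-5,6,7,8-tetrahydronaphthalene-2-carboxylate | COC(=O)c1cc2c(c(OCOC)c1OC)[C@H](C)CC[C@H]2[C@@H](C)CCC[C@H](C)CO[Si](C)(C)C(C)(C)C | intermediate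
22 | methyl (5R,8S)-4-hydroxy-8-[(2S,6S)-7-hydroxy-6-methylheptan-2-yl]-3-methoxy-5-methyl-5,6,7,8-tetrahydronaphthalene-2-carboxylate | COC(=O)c1cc2c(c(O)c1OC)[C@H](C)CC[C@H]2[C@@H](C)CCC[C@H](C)CO | target

**Count and risks**

Total step count: 15. Longest linear sequence: 13 steps (steps 1–3, then 6–15).

Steps most likely to fail:

Step 13. The vinyl group is twisted out of conjugation by its two ortho neighbours, so hydrocupration may be slow or lose its benzylic regiocontrol. The copper hydride could then reduce the C–Br bond, or the benzylic copper could be protonated before it closes the ring; the ligand may also be mismatched with the C4 centre. Fallback by ring-closing metathesis and asymmetric hydrogenation, setting out from 16 and coming back at 19: Suzuki–Miyaura coupling of 16 with isopropenylboronic acid pinacol ester (Pd(OAc)2, SPhos, K3PO4) would give (3S,4S,8S)-9-(tert-butyldimethylsilyloxy)-3-[4-methoxy-3-(methoxymethoxy)-2-(prop-1-en-2-yl)phenyl]-4,8-dimethylnonan-1-ol F1. Dess–Martin oxidation would give (3S,4S,8S)-9-(tert-butyldimethylsilyloxy)-3-[4-methoxy-3-(methoxymethoxy)-2-(prop-1-en-2-yl)phenyl]-4,8-dimethylnonanal F2. Wittig methylenation (Ph3P=CH2, THF) would give tert-butyl{[(2S,6S,7S)-7-[4-methoxy-3-(methoxymethoxy)-2-(prop-1-en-2-yl)phenyl]-2,6-dimethyldec-9-en-1-yl]oxy}dimethylsilane F3. Ring-closing metathesis with the second-generation Grubbs catalyst RuCl2(=CHPh)(PCy3)(H2IMes) would close the same C1–C2 bond as a double bond in tert-butyl{[(2S,6S)-6-[(1S)-6-methoxy-5-(methoxymethoxy)-4-methyl-1,2-dihydronaphthalen-1-yl]-2-methylheptyl]oxy}dimethylsilane F4. Hydrogenation with a chiral iridium phosphine–oxazoline catalyst, [Ir(cod)(L)]B(ArF)4 with L = 4-tert-butyl-2-[2-(diphenylphosphino)phenyl]-2-oxazoline, under H2 would then return to 19. The ligand enantiomer is chosen to deliver hydrogen to the face of C1 that carries the C4 side chain, which is catalyst control against a modest substrate bias.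

Step 6. The ortho-bromo aryl group may slow ionisation of the allylic alcohol to the allyl-iridium species, leaving self-aldol of the aldehyde to compete, and the diastereocontrol could erode if the product aldehyde re-enters enamine equilibria. Fallback by Ireland–Claisen rearrangement with 1,3-chirality transfer, setting out from 7 and 9 and coming back at 12: Pinnick oxidation of 7 (NaClO2, NaH2PO4, 2-methylbut-2-ene) would give (S)-7-(tert-butyldimethylsilyloxy)-6-methylheptanoic acid F5. Wittig reaction of 9 with 1-(triphenylphosphoranylidene)propan-2-one would give (E)-4-[2-bromo-4-methoxy-3-(methoxymethoxy)phenyl]but-3-en-2-one F6. CBS reduction ((S)-2-methyl-CBS-oxazaborolidine, BH3·SMe2) would give (R,E)-4-[2-bromo-4-methoxy-3-(methoxymethoxy)phenyl]but-3-en-2-ol F7. Esterification of F7 with F5 (DCC, DMAP) would give (R,E)-4-[2-bromo-4-methoxy-3-(methoxymethoxy)phenyl]but-3-en-2-yl (S)-7-(tert-butyldimethylsilyloxy)-6-methylheptanoate F8. Ireland–Claisen rearrangement (LiN(iPr)2, THF, −78 °C; Me3SiCl; warm to rt) should proceed through the E(O)-enolate and a chair transition state with the carbinol methyl equatorial, giving the anti acid (2S,3S,E)-3-[2-bromo-4-methoxy-3-(methoxymethoxy)phenyl]-2-[(4S)-5-(tert-butyldimethylsilyloxy)-4-methylpentyl]hex-4-enoic acid F9. LiAlH4 reduction at 0 °C would give (2S,3S,E)-3-[2-bromo-4-methoxy-3-(methoxymethoxy)phenyl]-2-[(4S)-5-(tert-butyldimethylsilyloxy)-4-methylpentyl]hex-4-en-1-ol F10. Ethenolysis (ethene, second-generation Grubbs catalyst RuCl2(=CHPh)(PCy3)(H2IMes), CH2Cl2, 40 °C) would trim the propenyl group to the vinyl group of 12.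

Step 14. Deprotonation may occur at a benzylic position or at the MOM methylene instead of C6, lithiation beside the single methoxy director may be incomplete, and the aryllithium may add twice to the chloroformate. Fallback by electrophilic bromination and palladium-catalysed methoxycarbonylation, setting out from 19 and coming back at 22: methanolic HCl would remove both protecting groups to give (5S,8R)-5-[(2S,6S)-7-hydroxy-6-methylheptan-2-yl]-2-methoxy-8-methyl-5,6,7,8-tetrahydronaphthalen-1-ol F11. Ac2O and pyridine would give (2S,6S)-6-[(1S,4R)-5-acetoxy-6-methoxy-4-methyl-1,2,3,4-tetrahydronaphthalen-1-yl]-2-methylheptyl acetate F12, in which the ring is activated mainly by the C7 methoxy group. NBS in MeCN should then brominate C6, the one free position ortho or para to that group, to give (2S,6S)-6-[(1S,4R)-5-acetoxy-7-bromo-6-methoxy-4-methyl-1,2,3,4-tetrahydronaphthalen-1-yl]-2-methylheptyl acetate F13. Carbonylation (Pd(OAc)2, 1,3-bis(diphenylphosphino)propane, CO, MeOH, Et3N, DMF, 80 °C) would give methyl (5R,8S)-4-acetoxy-8-[(2S,6S)-7-acetoxy-6-methylheptan-2-yl]-3-methoxy-5-methyl-5,6,7,8-tetrahydronaphthalene-2-carboxylate F14. K2CO3 in MeOH would remove both acetates and give 22.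

**Further compounds**

F1 | step 13 | (3S,4S,8S)-9-(tert-butyldimethylsilyloxy)-3-[4-methoxy-3-(methoxymethoxy)-2-(prop-1-en-2-yl)phenyl]-4,8-dimethylnonan-1-ol | COCOc1c(OC)ccc([C@@H](CCO)[C@@H](C)CCC[C@H](C)CO[Si](C)(C)C(C)(C)C)c1C(C)=C
F2 | step 13 | (3S,4S,8S)-9-(tert-butyldimethylsilyloxy)-3-[4-methoxy-3-(methoxymethoxy)-2-(prop-1-en-2-yl)phenyl]-4,8-dimethylnonanal | COCOc1c(OC)ccc([C@@H](CC=O)[C@@H](C)CCC[C@H](C)CO[Si](C)(C)C(C)(C)C)c1C(C)=C
F3 | step 13 | tert-butyl{[(2S,6S,7S)-7-[4-methoxy-3-(methoxymethoxy)-2-(prop-1-en-2-yl)phenyl]-2,6-dimethyldec-9-en-1-yl]oxy}dimethylsilane | COCOc1c(OC)ccc([C@@H](CC=C)[C@@H](C)CCC[C@H](C)CO[Si](C)(C)C(C)(C)C)c1C(C)=C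
F4 | step 13 | tert-butyl{[(2S,6S)-6-[(1S)-6-methoxy-5-(methoxymethoxy)-4-methyl-1,2-dihydronaphthalen-1-yl]-2-methylheptyl]oxy}dimethylsilane | COc1ccc2c(c1OCOC)C(C)=CC[C@H]2[C@@H](C)CCC[C@H](C)CO[Si](C)(C)C(C)(C)C
F5 | step 6 | (S)-7-(tert-butyldimethylsilyloxy)-6-methylheptanoic acid | OC(=O)CCCC[C@H](C)CO[Si](C)(C)C(C)(C)C
F6 | step 6 | (E)-4-[2-bromo-4-methoxy-3-(methoxymethoxy)phenyl]but-3-en-2-one | CC(=O)/C=C/c1ccc(OC)c(OCOC)c1Br
F7 | step 6 | (R,E)-4-[2-bromo-4-methoxy-3-(methoxymethoxy)phenyl]but-3-en-2-ol | C[C@@H](O)/C=C/c1ccc(OC)c(OCOC)c1Br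
F8 | step 6 | (R,E)-4-[2-bromo-4-methoxy-3-(methoxymethoxy)phenyl]but-3-en-2-yl (S)-7-(tert-butyldimethylsilyloxy)-6-methylheptanoate | C[C@@H](OC(=O)CCCC[C@H](C)CO[Si](C)(C)C(C)(C)C)/C=C/c1ccc(OC)c(OCOC)c1Br
F9 | step 6 | (2S,3S,E)-3-[2-bromo-4-methoxy-3-(methoxymethoxy)phenyl]-2-[(4S)-5-(tert-butyldimethylsilyloxy)-4-methylpentyl]hex-4-enoic acid | COCOc1c(OC)ccc([C@@H](/C=C/C)[C@@H](C(=O)O)CCC[C@H](C)CO[Si](C)(C)C(C)(C)C)c1Br
F10 | step 6 | (2S,3S,E)-3-[2-bromo-4-methoxy-3-(methoxymethoxy)phenyl]-2-[(4S)-5-(tert-butyldimethylsilyloxy)-4-methylpentyl]hex-4-en-1-ol | COCOc1c(OC)ccc([C@@H](/C=C/C)[C@@H](CO)CCC[C@H](C)CO[Si](C)(C)C(C)(C)C)c1Br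
F11 | step 14 | (5S,8R)-5-[(2S,6S)-7-hydroxy-6-methylheptan-2-yl]-2-methoxy-8-methyl-5,6,7,8-tetrahydronaphthalen-1-ol | COc1ccc2c(c1O)[C@H](C)CC[C@H]2[C@@H](C)CCC[C@H](C)CO
F12 | step 14 | (2S,6S)-6-[(1S,4R)-5-acetoxy-6-methoxy-4-methyl-1,2,3,4-tetrahydronaphthalen-1-yl]-2-methylheptyl acetate | COc1ccc2c(c1OC(C)=O)[C@H](C)CC[C@H]2[C@@H](C)CCC[C@H](C)COC(C)=O
F13 | step 14 | (2S,6S)-6-[(1S,4R)-5-acetoxy-7-bromo-6-methoxy-4-methyl-1,2,3,4-tetrahydronaphthalen-1-yl]-2-methylheptyl acetate | COc1c(Br)cc2c(c1OC(C)=O)[C@H](C)CC[C@H]2[C@@H](C)CCC[C@H](C)COC(C)=O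
F14 | step 14 | methyl (5R,8S)-4-acetoxy-8-[(2S,6S)-7-acetoxy-6-methylheptan-2-yl]-3-methoxy-5-methyl-5,6,7,8-tetrahydronaphthalene-2-carboxylate | COC(=O)c1cc2c(c(OC(C)=O)c1OC)[C@H](C)CC[C@H]2[C@@H](C)CCC[C@H](C)COC(C)=O
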